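## Retrosynthetic overview

1. Last bond: the C8–O ester, made by joining unprotected vanillic acid to the hindered secondary alcohol of the fully oxidised core; the C3 acetate (boronate-templated) and the 5,6-oxirane (hydroxyl-directed) are installed just before.
2. The C3–O and C8–O bonds, and the trans ring-fusion hydrogen, come from a double nucleophilic epoxidation of a cross-conjugated bicyclic trienone under control of the angular methyl, followed by reductive opening; isopropyl addition to the resulting ketone gives the tertiary carbinol.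
3. The trienone comes from a bicyclic aldol by dehydration and dehydrogenation; the seven-membered ring is closed by ring-closing metathesis.
4. The metathesis diene comes from 3-allylcyclopentenone by enantioselective conjugate methylation with aldol trapping by 3-methylbut-3-enal; this sets the quaternary centre that steers every later stereocentre.
5. Ring order: the cyclopentane is bought, the cycloheptene is closed second, the oxirane is the last ring.

Assumption: bicyclic compounds carry azulene numbering (C1 isopropyl carbinol, C3 acetoxy carbon, C3a angular-methyl carbon, C5/C6 oxirane, C8 ester carbon, C8a ring-fusion CH), and α means the face opposite the angular methyl.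

## Route

Step 1
Reactants: 1 3-ethoxycyclopent-2-en-1-one
Product: 3 3-allylcyclopent-2-en-1-one, via tertiary allylic alcohol 2 (not isolated)
Conditions: allylMgBr (1.2 equiv), THF, 0 °C; then 1 M HCl, 0 °C, 15 min
Reagents that add atoms: allylmagnesium bromide, C=CC[Mg]Br
Why: Stork–Danheiser transposition, in which 1,2-addition to the vinylogous ester and acid-induced loss of ethanol move the carbonyl and leave the allyl group on the β-carbon; no stereocentre is formed.

Step 2
Reactants: 4 3-methylbut-3-en-1-ol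
Product: 5 3-methylbut-3-enal
Conditions: Dess–Martin periodinane, CH2Cl2, 0 °C to rt; cold filtered solution used at once
Reagents that add atoms: none
Why: Dess–Martin oxidation is mild and non-basic, so the β,γ-unsaturated aldehyde is obtained without migration of the double bond into conjugation.

Step 3
Reactants: 3 3-allylcyclopent-2-en-1-one; 5 3-methylbut-3-enal
Product: 7 (3R)-3-allyl-2-(1-hydroxy-3-methylbut-3-en-1-yl)-3-methylcyclopentan-1-one (diastereomer mixture at C2/C1'), via dimethylaluminium enolate 6 (not isolated)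
Conditions: Cu(OTf)2 (5 mol %), enantiopure sulfonate-bearing N-heterocyclic carbene ligand as Ag2(NHC)2 (2.5 mol %, the enantiomer that gives the R centre), Me3Al (3 equiv), THF, −78 °C; then 5 (3 equiv), −78 to −30 °C; aq. Rochelle salt
Reagents that add atoms: trimethylaluminium, C[Al](C)C
Why: Copper-catalysed asymmetric conjugate addition of Me3Al to the β-substituted cyclopentenone sets the quaternary R centre under ligand control, and the regiodefined aluminium enolate is trapped in an aldol reaction; the two further centres form unselectively and are erased in step 5.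

Step 4
Reactants: 7 (3R)-3-allyl-2-(1-hydroxy-3-methylbut-3-en-1-yl)-3-methylcyclopentan-1-one
Product: 8 (3aR)-8-hydroxy-3a,6-dimethyl-2,3,3a,4,7,8-hexahydroazulen-1(8aH)-one (diastereomer mixture at C8/C8a)
Conditions: second-generation Grubbs catalyst (5 mol %), CH2Cl2, 40 °C
Reagents that add atoms: none
Why: Ring-closing metathesis between the allyl group and the 1,1-disubstituted alkene closes the seven-membered ring as a trisubstituted cycloalkene; both fusion diastereomers cyclise and converge in step 5.

Step 5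
Reactants: 8 (3aR)-8-hydroxy-3a,6-dimethyl-2,3,3a,4,7,8-hexahydroazulen-1(8aH)-one
Product: 10 (3aR)-3a,6-dimethyl-3,3a,4,7-tetrahydroazulen-1(2H)-one, via mesylate 9 (not isolated)
Conditions: MsCl, Et3N, DMAP (cat.), CH2Cl2, 0 °C to rt
Reagents that add atoms: none
Why: Mesylation and E1cB elimination through the ketone enolate remove both undefined centres and give the ring-fusion enone, whose alkene geometry is fixed by the ring.

Step 6
Reactants: 10 (3aR)-3a,6-dimethyl-3,3a,4,7-tetrahydroazulen-1(2H)-one
Product: 12 (3aS)-3a,6-dimethyl-4,7-dihydroazulen-1(3aH)-one, via lithium dienolate 11 (not isolated)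
Conditions: LDA (1.1 equiv), THF, −78 °C; then N-tert-butylbenzenesulfinimidoyl chloride, −78 °C
Reagents that add atoms: none
Why: Mukaiyama dehydrogenation, in which kinetic α'-deprotonation at C2, S-sulfilimination and syn-elimination introduce the C2=C3 double bond and give the cross-conjugated dienone; the quaternary centre is untouched (the descriptor changes only through priorities).

Step 7
Reactants: 12 (3aS)-3a,6-dimethyl-4,7-dihydroazulen-1(3aH)-one
Product: 13 (2R,3R,3aS,8S,8aR)-2,3:8,8a-diepoxy-3a,6-dimethyl-2,3,3a,4,7,8-hexahydroazulen-1(8aH)-one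
Conditions: 30% aq. H2O2 (4 equiv), LiOH (0.3 equiv), MeOH, 0 °C
Reagents that add atoms: hydrogen peroxide, OO
Why: Weitz–Scheffer nucleophilic epoxidation, in which hydroperoxide adds to both enone β-carbons and each enolate closes on oxygen on the face opposite the adjacent angular methyl (as with 1-en-3-one and 16-en-20-one steroids); this sets the C3–O and C8–O bonds α and leaves the electron-rich C5=C6 alkene alone.

Step 8
Reactants: 13 (2R,3R,3aS,8S,8aR)-2,3:8,8a-diepoxy-3a,6-dimethyl-2,3,3a,4,7,8-hexahydroazulen-1(8aH)-one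
Product: 14 (3S,3aR,8S,8aS)-3,8-dihydroxy-3a,6-dimethyl-2,3,3a,4,7,8-hexahydroazulen-1(8aH)-one
Conditions: SmI2 (4.5 equiv), THF–MeOH, −90 °C
Reagents that add atoms: none
Why: Samarium diiodide reduction of α,β-epoxy ketones cleaves each Cα–O bond with retention at the carbinol carbons, and the samarium enolate at C8a is protonated from the α face (anti to the angular methyl, on the side of the new C8 alkoxide), which gives the trans ring fusion.

Step 9
Reactants: 14 (3S,3aR,8S,8aS)-3,8-dihydroxy-3a,6-dimethyl-2,3,3a,4,7,8-hexahydroazulen-1(8aH)-one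
Product: 15 (1R,3S,3aR,8S,8aS)-1-isopropyl-3a,6-dimethyl-1,2,3,3a,4,7,8,8a-octahydroazulene-1,3,8-triol
Conditions: LaCl3·2LiCl (1.5 equiv), THF, 0 °C; i-PrMgCl (4 equiv), −78 to 0 °C; aq. NH4Cl
Reagents that add atoms: isopropylmagnesium chloride, CC(C)[Mg]Cl
Why: Lanthanum-promoted Grignard 1,2-addition suppresses enolisation and retro-aldol cleavage, and isopropyl enters from the α face, anti to the angular methyl and to the C8a–C8 bond, so the tertiary hydroxyl is β.

Step 10
Reactants: 15 (1R,3S,3aR,8S,8aS)-1-isopropyl-3a,6-dimethyl-1,2,3,3a,4,7,8,8a-octahydroazulene-1,3,8-triol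
Product: 16 (1R,3S,3aR,5S,6R,8S,8aS)-5,6-epoxy-1-isopropyl-3a,6-dimethyldecahydroazulene-1,3,8-triol
Conditions: VO(acac)2 (5 mol %), t-BuOOH (1.5 equiv), CH2Cl2, 0 °C to rt
Reagents that add atoms: tert-butyl hydroperoxide, CC(C)(C)OO
Why: Vanadium-catalysed hydroxyl-directed epoxidation, in which the homoallylic C8 hydroxyl binds the metal peroxide and delivers oxygen to its own α face of the trisubstituted alkene.

Step 11
Reactants: 16 (1R,3S,3aR,5S,6R,8S,8aS)-5,6-epoxy-1-isopropyl-3a,6-dimethyldecahydroazulene-1,3,8-triol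
Product: 19 (1R,3S,3aR,5S,6R,8S,8aS)-5,6-epoxy-1,8-dihydroxy-1-isopropyl-3a,6-dimethyldecahydroazulen-3-yl acetate, via cyclic boronate 17 (not isolated), via acetylated boronate 18 (not isolated)
Conditions: PhB(OH)2 (1.05 equiv), toluene, 4 Å MS, rt; Ac2O, pyridine, DMAP (cat.), rt; then 30% H2O2, pH 7 buffer, THF, 0 °C
Reagents that add atoms: acetic anhydride, CC(=O)OC(C)=O
Why: Transient boronic ester protection, in which only the C1/C8 1,3-diol can form a six-membered phenylboronate, so acetylation reaches the C3 hydroxyl alone and oxidative deboronation frees the diol; no stereocentre changes.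

Step 12
Reactants: 19 (1R,3S,3aR,5S,6R,8S,8aS)-5,6-epoxy-1,8-dihydroxy-1-isopropyl-3a,6-dimethyldecahydroazulen-3-yl acetate; 20 vanillic acid
Product: 23 (1R,3S,3aR,5S,6R,8S,8aS)-3-acetoxy-5,6-epoxy-1-hydroxy-1-isopropyl-3a,6-dimethyldecahydroazulen-8-yl 4-hydroxy-3-methoxybenzoate (CNP0241679.3), via mixed anhydride 21 (not isolated), via oxoketene 22 (not isolated)
Conditions: 20 (3 equiv), 2,4,6-trichlorobenzoyl chloride (3 equiv), Et3N (3 equiv), THF, 0 °C; this solution added over 4 h to 19, Et3N (4 equiv), DMAP (0.2 equiv), toluene, 45 °C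
Reagents that add atoms: none
Why: Proposed new method: vanillic acid is activated at the carboxyl group only, base then ionises the free phenol and the phenoxide expels trichlorobenzoate (E1cB) to give the p-quinonoid oxoketene 22, a small sp-centred electrophile to which the hindered C8 hydroxyl adds with re-aromatisation and retention at C8; aryl esters formed by competing phenoxide capture still carry a p-phenoxide and an aryloxide leaving group and so re-enter the ketene manifold, whereas the alkyl ester cannot eliminate and accumulates, so no phenol protection is needed; the closest known reaction type is the Yamaguchi esterification combined with the dissociative acyl transfer established for aryl 4-hydroxybenzoates.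

## Compound list

1 | 3-ethoxycyclopent-2-en-1-one | CCOC1=CC(=O)CC1 | starting material
2 | 1-allyl-3-ethoxycyclopent-2-en-1-ol (racemic) | C=CCC1(O)C=C(OCC)CC1 | intermediate
3 | 3-allylcyclopent-2-en-1-one | C=CCC1=CC(=O)CC1 | intermediate
4 | 3-methylbut-3-en-1-ol | C=C(C)CCO | starting material
5 | 3-methylbut-3-enal | C=C(C)CC=O | intermediate
6 | dimethylaluminium enolate of (R)-3-allyl-3-methylcyclopentanone (enolate double bond towards the quaternary carbon) | C=CC[C@@]1(C)CCC(O[Al](C)C)=C1 | intermediate
7 | (3R)-3-allyl-2-(1-hydroxy-3-methylbut-3-en-1-yl)-3-methylcyclopentan-1-one (diastereomer mixture at C2/C1') | C=CC[C@@]1(C)CCC(=O)C1C(O)CC(C)=C | intermediate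
8 | (3aR)-8-hydroxy-3a,6-dimethyl-2,3,3a,4,7,8-hexahydroazulen-1(8aH)-one (diastereomer mixture at C8/C8a) | OC1CC(C)=CC[C@@]2(C)CCC(=O)C12 | intermediate
9 | 8-O-methanesulfonate of 8 | CS(=O)(=O)OC1CC(C)=CC[C@@]2(C)CCC(=O)C12 | intermediate
10 | (3aR)-3a,6-dimethyl-3,3a,4,7-tetrahydroazulen-1(2H)-one | O=C1CC[C@]2(C)CC=C(C)CC=C12 | intermediate
11 | lithium α'-enolate of 10 (O–Li on C1, C1=C2) | [Li]OC1=CC[C@]2(C)CC=C(C)CC=C12 | intermediate
12 | (3aS)-3a,6-dimethyl-4,7-dihydroazulen-1(3aH)-one | O=C1C=C[C@]2(C)CC=C(C)CC=C12 | intermediate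
13 | (2R,3R,3aS,8S,8aR)-2,3:8,8a-diepoxy-3a,6-dimethyl-2,3,3a,4,7,8-hexahydroazulen-1(8aH)-one (both oxiranes α) | O=C1[C@@H]2O[C@@H]2[C@]2(C)CC=C(C)C[C@@H]3O[C@]123 | intermediate
14 | (3S,3aR,8S,8aS)-3,8-dihydroxy-3a,6-dimethyl-2,3,3a,4,7,8-hexahydroazulen-1(8aH)-one | O[C@H]1CC(C)=CC[C@@]2(C)[C@@H](O)CC(=O)[C@H]12 | intermediate
15 | (1R,3S,3aR,8S,8aS)-1-isopropyl-3a,6-dimethyl-1,2,3,3a,4,7,8,8a-octahydroazulene-1,3,8-triol | O[C@H]1CC(C)=CC[C@@]2(C)[C@@H](O)C[C@@](O)(C(C)C)[C@H]12 | intermediate
16 | (1R,3S,3aR,5S,6R,8S,8aS)-5,6-epoxy-1-isopropyl-3a,6-dimethyldecahydroazulene-1,3,8-triol | O[C@H]1C[C@@]2(C)O[C@H]2C[C@@]2(C)[C@@H](O)C[C@@](O)(C(C)C)[C@H]12 | intermediate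
17 | cyclic 1,8-O-phenylboronate of 16 (C3 hydroxyl free) | O1[C@H]2C[C@@]3(C)O[C@H]3C[C@@]3(C)[C@@H](O)C[C@@](OB1c4ccccc4)(C(C)C)[C@H]23 | intermediate
18 | 3-O-acetyl cyclic 1,8-O-phenylboronate of 16 | O1[C@H]2C[C@@]3(C)O[C@H]3C[C@@]3(C)[C@@H](OC(C)=O)C[C@@](OB1c4ccccc4)(C(C)C)[C@H]23 | intermediate
19 | (1R,3S,3aR,5S,6R,8S,8aS)-5,6-epoxy-1,8-dihydroxy-1-isopropyl-3a,6-dimethyldecahydroazulen-3-yl acetate | O[C@H]2C[C@@]3(C)O[C@H]3C[C@@]3(C)[C@@H](OC(C)=O)C[C@@](O)(C(C)C)[C@H]23 | intermediate
20 | vanillic acid (4-hydroxy-3-methoxybenzoic acid) | COc1cc(C(=O)O)ccc1O | starting material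
21 | 4-hydroxy-3-methoxybenzoic 2,4,6-trichlorobenzoic anhydride | COc1cc(C(=O)OC(=O)c2c(Cl)cc(Cl)cc2Cl)ccc1O | intermediate
22 | 2-methoxy-4-(oxomethylidene)cyclohexa-2,5-dien-1-one | COC1=CC(=C=O)C=CC1=O | intermediate
23 | (1R,3S,3aR,5S,6R,8S,8aS)-3-acetoxy-5,6-epoxy-1-hydroxy-1-isopropyl-3a,6-dimethyldecahydroazulen-8-yl 4-hydroxy-3-methoxybenzoate | COc1cc(C(=O)O[C@H]2C[C@@]3(C)O[C@H]3C[C@@]3(C)[C@@H](OC(C)=O)C[C@@](O)(C(C)C)[C@H]23)ccc1O | target

## Step count and risks

Total steps: 12. Longest linear sequence: 11 (1 → 3 → 7 → 8 → 10 → 12 → 13 → 14 → 15 → 16 → 19 → 23; the oxidation of 4 to 5 is the one side step).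

The three steps most likely to fail:

The conjugate methylation with aldol trapping (step 3) may suffer if the aluminium enolate is sluggish, if excess Me3Al methylates the aldehyde, or if the β,γ-unsaturated aldehyde isomerises. The fallback sets out from 3 and separates the events. The same copper-catalysed methyl addition is quenched with acid to give (R)-3-allyl-3-methylcyclopentan-1-one F1. 2-Iodoxybenzoic acid in DMSO at 70 °C dehydrogenates the only side that carries a β-hydrogen, giving (R)-4-allyl-4-methylcyclopent-2-en-1-one F2. LDA at −78 °C removes the only enolisable proton (next to the quaternary carbon) and the lithium enolate adds to 5, giving (4S)-4-allyl-5-(1-hydroxy-3-methylbut-3-en-1-yl)-4-methylcyclopent-2-en-1-one F3. Ring-closing metathesis with the second-generation Grubbs catalyst gives (3aS)-8-hydroxy-3a,6-dimethyl-3a,4,7,8-tetrahydroazulen-1(8aH)-one F4. MsCl/Et3N converts this through its methanesulfonate F5 into trienone 12, where the fallback returns to the route; steps 4 to 6 are then not needed.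

The double nucleophilic epoxidation (step 7) may fail if base moves the skipped diene into conjugation or if the hindered C2=C3 enone reacts too slowly. The fallback sets out from 12 and replaces peroxide by boron. CuCl/NaOt-Bu/Xantphos-catalysed double conjugate borylation with B2pin2 and MeOH in THF places boron on both β-carbons anti to the angular methyl, giving (3S,3aS,8S,8aR)-3a,6-dimethyl-3,8-bis(4,4,5,5-tetramethyl-1,3,2-dioxaborolan-2-yl)-2,3,3a,4,7,8-hexahydroazulen-1(8aH)-one F6. NaBO3 oxidation with retention gives diol ketone 14, where the route is rejoined; step 8 is then not needed.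

The proposed new step, the protecting-group-free vanilloylation (step 12), may fail through oligomerisation of the oxoketene or too slow capture by the hindered alcohol. The fallback uses known chemistry and sets out from 19. Yamaguchi esterification with commercial 4-acetoxy-3-methoxybenzoic acid (2,4,6-trichlorobenzoyl chloride, Et3N, then DMAP, toluene) gives (1R,3S,3aR,5S,6R,8S,8aS)-3-acetoxy-5,6-epoxy-1-hydroxy-1-isopropyl-3a,6-dimethyldecahydroazulen-8-yl 4-acetoxy-3-methoxybenzoate F7. Pyrrolidine in CH2Cl2 at 0 °C removes only the phenolic acetate and returns to 23.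

Further compounds
F1 | step 3 | (R)-3-allyl-3-methylcyclopentan-1-one | C=CC[C@@]1(C)CCC(=O)C1
F2 | step 3 | (R)-4-allyl-4-methylcyclopent-2-en-1-one | C=CC[C@@]1(C)C=CC(=O)C1
F3 | step 3 | (4S)-4-allyl-5-(1-hydroxy-3-methylbut-3-en-1-yl)-4-methylcyclopent-2-en-1-one (diastereomer mixture at C5/C1') | C=CC[C@@]1(C)C=CC(=O)C1C(O)CC(C)=C
F4 | step 3 | (3aS)-8-hydroxy-3a,6-dimethyl-3a,4,7,8-tetrahydroazulen-1(8aH)-one (diastereomer mixture at C8/C8a) | OC1CC(C)=CC[C@@]2(C)C=CC(=O)C12
F5 | step 3 | 8-O-methanesulfonate of F4 | CS(=O)(=O)OC1CC(C)=CC[C@@]2(C)C=CC(=O)C12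
F6 | step 7 | (3S,3aS,8S,8aR)-3a,6-dimethyl-3,8-bis(4,4,5,5-tetramethyl-1,3,2-dioxaborolan-2-yl)-2,3,3a,4,7,8-hexahydroazulen-1(8aH)-one | CC5(C)OB(OC5(C)C)[C@H]1CC(C)=CC[C@@]2(C)[C@@H](B3OC(C)(C)C(C)(C)O3)CC(=O)[C@H]12
F7 | step 12 | (1R,3S,3aR,5S,6R,8S,8aS)-3-acetoxy-5,6-epoxy-1-hydroxy-1-isopropyl-3a,6-dimethyldecahydroazulen-8-yl 4-acetoxy-3-methoxybenzoate | COc1cc(C(=O)O[C@H]2C[C@@]3(C)O[C@H]3C[C@@]3(C)[C@@H](OC(C)=O)C[C@@](O)(C(C)C)[C@H]23)ccc1OC(C)=O
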